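**Retrosynthetic overview** (target numbering: C1 = C(NH2)CO2H, C2 = CH–O-octanoyl, C3 = C(OH)Ph)
1. Fusarilin A ⇐ hydrogenolysis of N-Cbz benzyl ester 20; the tertiary C3–OH ⇐ carbamate-directed epoxidation of cyclopentene 17 (octanoate already on C2–O), selenolate opening at C4, tin hydride deselenation.
2. Cyclopentene 16 (the only carbocycle) ⇐ ring-closing metathesis of diene 15 (allyl on C1, 1-phenylvinyl on C2).
3. Quaternary C1 ⇐ allylation of the ester enolate of trans-oxazolidine 12, anti to the C2 substituent (C2 controls C1).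
4. C1–C2 bond and the C2 carbinol ⇐ intermolecular syn-aldol of the titanium aza-enolate of the (S)-Schöllkopf bislactim ether 4 with 2-phenylacrolein 3.
5. Ring order: temporary oxazolidine (step 6, opened in step 8), then cyclopentene (step 9), then temporary oxirane (step 11, opened in step 12).

Assumption: the target is the free (zwitterionic) amino acid (1S,2R,3S)-1-amino-3-hydroxy-2-(octanoyloxy)-3-phenylcyclopentane-1-carboxylic acid; reagents that appear only on the Conditions or reagent lines are bought.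

**Step 1**
Reactants: 1 phenylacetaldehyde
Product: 3 2-phenylprop-2-enal (atropaldehyde), via Mannich base 2 (not isolated)
Conditions: 37% aq. CH2O (1.2 equiv), pyrrolidine (10 mol%), EtCO2H (10 mol%), iPrOH, 45 °C, 1 h; used fresh
Reagents that add atoms: formaldehyde C=O
Why: Amine-catalysed Mannich condensation (α-methylenation): the enamine of 1 adds to the formaldehyde iminium ion and the Mannich base loses pyrrolidine to give the enal; no stereocentre is formed.

**Step 2**
Reactants: 4 (2S)-3,6-dimethoxy-2-(propan-2-yl)-2,5-dihydropyrazine; 3 2-phenylprop-2-enal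
Product: 7 (2S,5R)-5-[(1S)-1-hydroxy-2-phenylprop-2-en-1-yl]-3,6-dimethoxy-2-(propan-2-yl)-2,5-dihydropyrazine, via lithiated bislactim ether 5 (not isolated), via titanium aza-enolate 6 (not isolated)
Conditions: n-BuLi (1.05 equiv), THF, −78 °C; ClTi(NEt2)3 (1.1 equiv), −78 °C, 1 h; 3 (1.2 equiv), −78 °C, 4 h; pH 7 buffer; chromatography
Reagents that add atoms: none
Why: Schöllkopf bislactim ether aldol: the titanium aza-enolate adds 1,2 to the aldehyde through a closed Zimmerman–Traxler transition state on the ring face trans to the isopropyl group, giving the syn (threo) adduct whose (S)-carbinol becomes C2 of the target (the ring centre C5 is erased in step 7).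

**Step 3**
Reactants: 7 aldol adduct
Product: 8 methyl (2R,3S)-2-amino-3-hydroxy-4-phenylpent-4-enoate
Conditions: 0.25 M aq. HCl (2.2 equiv), MeCN, rt, 8 h; NaHCO3; methyl L-valinate removed by bulb-to-bulb distillation
Reagents that add atoms: water O
Why: Mild acid hydrolysis of both lactim ether (imidate) units releases the two amino methyl esters without touching the allylic alcohol or the stereocentres.

**Step 4**
Reactants: 8 amino ester
Product: 10 (2R,3S)-2-{[(benzyloxy)carbonyl]amino}-3-hydroxy-4-phenylpent-4-enoic acid, via lithium carboxylate 9 (not isolated)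
Conditions: LiOH·H2O (1.2 equiv), THF/H2O, 0 °C; then NaHCO3, CbzCl (1.2 equiv), 0 °C → rt; 1 M HCl to pH 2
Reagents that add atoms: lithium hydroxide [Li+].[OH-]; benzyl chloroformate O=C(Cl)OCc1ccccc1
Why: Saponification followed by Schotten–Baumann N-acylation; epimerisation at the α-carbon would be harmless because that centre is re-set in step 7, and the carbinol centre is untouched.

**Step 5**
Reactants: 10 N-Cbz acid
Product: 11 benzyl (2R,3S)-2-{[(benzyloxy)carbonyl]amino}-3-hydroxy-4-phenylpent-4-enoate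
Conditions: BnBr (1.1 equiv), KHCO3 (1.5 equiv), DMF, rt
Reagents that add atoms: benzyl bromide BrCc1ccccc1
Why: SN2 O-alkylation of the carboxylate gives a benzyl ester that can be removed at the end by hydrogenolysis without endangering the octanoate.

**Step 6**
Reactants: 11 benzyl ester
Product: 12 dibenzyl (4R,5S)-2,2-dimethyl-5-(1-phenylethenyl)-1,3-oxazolidine-3,4-dicarboxylate (4,5-trans)
Conditions: Me2C(OMe)2 (10 equiv), BF3·OEt2 (5 mol%), acetone, rt
Reagents that add atoms: 2,2-dimethoxypropane COC(C)(C)OC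
Why: Acid-catalysed transacetalisation (N,O-isopropylidenation) closes the trans-oxazolidine, which holds the C–O bond out of the enolate plane (no β-elimination) and places the 1-phenylvinyl group on one ring face.

**Step 7**
Reactants: 12 oxazolidine
Product: 14 dibenzyl (4S,5S)-2,2-dimethyl-5-(1-phenylethenyl)-4-(prop-2-en-1-yl)-1,3-oxazolidine-3,4-dicarboxylate (allyl trans to the 1-phenylethenyl group), via lithium enolate 13 (not isolated)
Conditions: LiN(SiMe3)2 (1.2 equiv), THF/DMPU, −78 °C, 45 min; allyl bromide (3 equiv), −78 → −40 °C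
Reagents that add atoms: allyl bromide C=CCBr
Why: Enolate alkylation with self-regeneration of the stereocentre (Seebach principle): the planar ester enolate is allylated on the face anti to the 5-(1-phenylvinyl) group, which sets the quaternary carbon (future C1, S) with the ester cis to that group.

**Step 8**
Reactants: 14 allylated oxazolidine
Product: 15 benzyl (2S,3S)-2-{[(benzyloxy)carbonyl]amino}-3-hydroxy-4-phenyl-2-(prop-2-en-1-yl)pent-4-enoate
Conditions: TsOH·H2O (0.2 equiv), MeOH, 40 °C
Reagents that add atoms: none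
Why: Acid-catalysed transacetalisation to methanol removes the isopropylidene group, so that the two alkene arms, trans on the oxazolidine, are free to meet in a ring.

**Step 9**
Reactants: 15 diene
Product: 16 benzyl (1S,2S)-1-{[(benzyloxy)carbonyl]amino}-2-hydroxy-3-phenylcyclopent-3-ene-1-carboxylate (OH cis to CO2Bn)
Conditions: (H2IMes)(PCy3)Cl2Ru=CHPh (second-generation Grubbs catalyst, 5 mol%), CH2Cl2 (0.01 M), 40 °C
Reagents that add atoms: none
Why: Ring-closing metathesis: the ruthenium carbene loads on the allyl group and closes onto the 1,1-disubstituted styrenyl alkene to give the trisubstituted cyclopentene with loss of ethylene; no stereocentre changes.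

**Step 10**
Reactants: 16 cyclopentenol
Product: 17 benzyl (1S,2S)-1-{[(benzyloxy)carbonyl]amino}-2-(octanoyloxy)-3-phenylcyclopent-3-ene-1-carboxylate
Conditions: n-C7H15COCl (1.5 equiv), pyridine (3 equiv), DMAP (0.2 equiv), CH2Cl2, 0 °C → rt
Reagents that add atoms: octanoyl chloride CCCCCCCC(=O)Cl
Why: DMAP-catalysed O-acylation of the only hydroxyl installs the natural octanoate and masks the allylic OH so that it cannot direct the next oxidation to the wrong face.

**Step 11**
Reactants: 17 cyclopentene octanoate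
Product: 18 benzyl (1R,2R,3S,5R)-3-{[(benzyloxy)carbonyl]amino}-2-(octanoyloxy)-1-phenyl-6-oxabicyclo[3.1.0]hexane-3-carboxylate (oxirane oxygen cis to NHCbz, trans to the octanoate)
Conditions: mCPBA (1.5 equiv), CH2Cl2/0.5 M aq. NaHCO3, 0 °C
Reagents that add atoms: mCPBA OOC(=O)c1cccc(Cl)c1
Why: Prilezhaev epoxidation under Henbest-type direction: the carbamate N–H hydrogen-bonds the peracid and delivers oxygen to the face cis to nitrogen, which is also the face anti to the allylic octanoate and the C1 ester, so the new C3–O bond is trans to the C2 ester.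

**Step 12**
Reactants: 18 epoxide
Product: 19 benzyl (1S,2R,3S,4S)-1-{[(benzyloxy)carbonyl]amino}-3-hydroxy-2-(octanoyloxy)-3-phenyl-4-(phenylselanyl)cyclopentane-1-carboxylate
Conditions: (PhSe)2 (0.6 equiv), NaBH4 (1.2 equiv), EtOH, 0 °C → rt; then 18, THF, rt; aq. NH4Cl
Reagents that add atoms: diphenyl diselenide c1ccc(cc1)[Se][Se]c1ccccc1
Why: SN2 epoxide opening by the soft selenolate at the less substituted C4 with inversion leaves the C3–O bond intact, so C3 keeps the configuration fixed in step 11 (tertiary OH cis to N, trans to the octanoate).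

**Step 13**
Reactants: 19 hydroxy selenide
Product: 20 benzyl (1S,2R,3S)-1-{[(benzyloxy)carbonyl]amino}-3-hydroxy-2-(octanoyloxy)-3-phenylcyclopentane-1-carboxylate
Conditions: Bu3SnH (2 equiv), AIBN (0.2 equiv), toluene, 90 °C
Reagents that add atoms: none
Why: Radical chain deselenation (tin hydride reduction) replaces the C–Se bond by C–H without affecting the esters, the carbamate or the tertiary alcohol.

**Step 14**
Reactants: 20 protected Fusarilin A
Product: 22 Fusarilin A, via carbamic acid 21 (not isolated)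
Conditions: H2 (1 atm), 10% Pd/C, EtOAc/MeOH, rt
Reagents that add atoms: none
Why: Hydrogenolysis cleaves the benzyl ester and the benzyl carbamate under neutral conditions and the carbamic acid loses CO2; the trans amino/acyloxy arrangement on the five-membered ring prevents O-to-N acyl shift.

**Compound list**
1 | phenylacetaldehyde | O=CCc1ccccc1 | starting material
2 | 2-phenyl-3-(pyrrolidin-1-yl)propanal (Mannich base, racemic) | O=CC(CN1CCCC1)c1ccccc1 | intermediate
3 | 2-phenylprop-2-enal (atropaldehyde) | C=C(C=O)c1ccccc1 | intermediate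
4 | (2S)-3,6-dimethoxy-2-(propan-2-yl)-2,5-dihydropyrazine ((S)-Schöllkopf bislactim ether) | COC1=N[C@@H](C(C)C)C(OC)=NC1 | starting material
5 | lithium salt of the C5 carbanion (aza-enolate) of 4 | COC1=N[C@@H](C(C)C)C(OC)=N[CH-]1.[Li+] | intermediate
6 | C5-[tris(diethylamido)titanium] derivative of 4 (tetravalent titanium aza-enolate, drawn C-bound) | COC1=N[C@@H](C(C)C)C(OC)=NC1[Ti](N(CC)CC)(N(CC)CC)N(CC)CC | intermediate
7 | (2S,5R)-5-[(1S)-1-hydroxy-2-phenylprop-2-en-1-yl]-3,6-dimethoxy-2-(propan-2-yl)-2,5-dihydropyrazine | COC1=N[C@@H](C(C)C)C(OC)=N[C@@H]1[C@@H](O)C(=C)c1ccccc1 | intermediate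
8 | methyl (2R,3S)-2-amino-3-hydroxy-4-phenylpent-4-enoate | COC(=O)[C@H](N)[C@@H](O)C(=C)c1ccccc1 | intermediate
9 | lithium (2R,3S)-2-amino-3-hydroxy-4-phenylpent-4-enoate | [Li+].[O-]C(=O)[C@H](N)[C@@H](O)C(=C)c1ccccc1 | intermediate
10 | (2R,3S)-2-{[(benzyloxy)carbonyl]amino}-3-hydroxy-4-phenylpent-4-enoic acid | OC(=O)[C@H](NC(=O)OCc1ccccc1)[C@@H](O)C(=C)c1ccccc1 | intermediate
11 | benzyl (2R,3S)-2-{[(benzyloxy)carbonyl]amino}-3-hydroxy-4-phenylpent-4-enoate | O=C(OCc1ccccc1)[C@H](NC(=O)OCc1ccccc1)[C@@H](O)C(=C)c1ccccc1 | intermediate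
12 | dibenzyl (4R,5S)-2,2-dimethyl-5-(1-phenylethenyl)-1,3-oxazolidine-3,4-dicarboxylate | CC1(C)O[C@@H](C(=C)c2ccccc2)[C@H](C(=O)OCc2ccccc2)N1C(=O)OCc1ccccc1 | intermediate
13 | lithium ester enolate of 12 (C4 planar, C5 S) | [Li+].[O-]C(OCc1ccccc1)=C2N(C(=O)OCc3ccccc3)C(C)(C)O[C@H]2C(=C)c4ccccc4 | intermediate
14 | dibenzyl (4S,5S)-2,2-dimethyl-5-(1-phenylethenyl)-4-(prop-2-en-1-yl)-1,3-oxazolidine-3,4-dicarboxylate | CC1(C)O[C@@H](C(=C)c2ccccc2)[C@@](CC=C)(C(=O)OCc2ccccc2)N1C(=O)OCc1ccccc1 | intermediate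
15 | benzyl (2S,3S)-2-{[(benzyloxy)carbonyl]amino}-3-hydroxy-4-phenyl-2-(prop-2-en-1-yl)pent-4-enoate | O=C(OCc1ccccc1)[C@@](CC=C)(NC(=O)OCc1ccccc1)[C@@H](O)C(=C)c1ccccc1 | intermediate
16 | benzyl (1S,2S)-1-{[(benzyloxy)carbonyl]amino}-2-hydroxy-3-phenylcyclopent-3-ene-1-carboxylate | O=C(OCc1ccccc1)[C@]1(NC(=O)OCc2ccccc2)CC=C(c2ccccc2)[C@@H]1O | intermediate
17 | benzyl (1S,2S)-1-{[(benzyloxy)carbonyl]amino}-2-(octanoyloxy)-3-phenylcyclopent-3-ene-1-carboxylate | O=C(OCc1ccccc1)[C@]1(NC(=O)OCc2ccccc2)CC=C(c2ccccc2)[C@@H]1OC(=O)CCCCCCC | intermediate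
18 | benzyl (1R,2R,3S,5R)-3-{[(benzyloxy)carbonyl]amino}-2-(octanoyloxy)-1-phenyl-6-oxabicyclo[3.1.0]hexane-3-carboxylate | O=C(OCc1ccccc1)[C@]2(NC(=O)OCc3ccccc3)C[C@H]4O[C@@]4(c5ccccc5)[C@@H]2OC(=O)CCCCCCC | intermediate
19 | benzyl (1S,2R,3S,4S)-1-{[(benzyloxy)carbonyl]amino}-3-hydroxy-2-(octanoyloxy)-3-phenyl-4-(phenylselanyl)cyclopentane-1-carboxylate | O=C(OCc1ccccc1)[C@]2(NC(=O)OCc3ccccc3)C[C@H]([Se]c4ccccc4)[C@](O)(c5ccccc5)[C@@H]2OC(=O)CCCCCCC | intermediate
20 | benzyl (1S,2R,3S)-1-{[(benzyloxy)carbonyl]amino}-3-hydroxy-2-(octanoyloxy)-3-phenylcyclopentane-1-carboxylate | O=C(OCc1ccccc1)[C@]1(NC(=O)OCc2ccccc2)CC[C@](O)(c2ccccc2)[C@@H]1OC(=O)CCCCCCC | intermediate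
21 | (1S,2R,3S)-1-(carboxyamino)-3-hydroxy-2-(octanoyloxy)-3-phenylcyclopentane-1-carboxylic acid (carbamic acid) | OC(=O)[C@]1(NC(=O)O)CC[C@](O)(c2ccccc2)[C@@H]1OC(=O)CCCCCCC | intermediate
22 | Fusarilin A, (1S,2R,3S)-1-amino-3-hydroxy-2-(octanoyloxy)-3-phenylcyclopentane-1-carboxylic acid | CCCCCCCC(=O)O[C@@H]1[C@](N)(C(=O)O)CC[C@]1(O)c1ccccc1 | target

**Totals**
Total step count: 14. Longest linear sequence: 14 steps (1 → 22; 13 steps from 4).

**Steps most likely to fail, with fallbacks**

Step 2 (aldol with the polymerisable enal 3; possible conjugate addition or lower syn selectivity). Fallback: the 1-phenylvinyl group is built after the aldol from a stable aldehyde. Setting out from 4, the same titanium aza-enolate 6 is added to anhydrous phenylglyoxal (distilled from the commercial hydrate), which reacts only at its aldehyde carbonyl to give the α-hydroxy ketone (2S,5R)-5-[(1R)-1-hydroxy-2-oxo-2-phenylethyl]-3,6-dimethoxy-2-(propan-2-yl)-2,5-dihydropyrazine F1. Wittig methylenation of its aryl ketone (Ph3P=CH2 from Ph3PCH3Br/KOtBu, 3 equiv, THF, 0 °C → rt) then comes back to the route at 7.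

Step 7 (intermolecular allylation of a hindered enolate to a quaternary centre; possible low conversion, ring-opening elimination or imperfect face selectivity). Fallback: the allyl group is delivered intramolecularly by an Ireland–Claisen rearrangement. Setting out from 10, allyl bromide/KHCO3/DMF gives the allyl ester prop-2-en-1-yl (2R,3S)-2-{[(benzyloxy)carbonyl]amino}-3-hydroxy-4-phenylpent-4-enoate F2. Acetonide formation as in step 6 gives the oxazolidine allyl ester F3. LiN(SiMe3)2/Me3SiCl in THF at −78 °C gives the silyl ketene acetal F4, which on warming rearranges [3,3] on the face anti to the 5-substituent to the trimethylsilyl ester F5. Aqueous work-up hydrolyses this to the 4-allyl oxazolidine-4-carboxylic acid F6, and benzylation (BnBr, KHCO3, DMF) comes back to the route at 14.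

Step 12 (selenolate attack at a secondary carbon next to a fully substituted one; possible slow opening or competing SN2 debenzylation of the ester). Fallback: the tertiary alcohol is made directly from the alkene by hydrogen-atom-transfer (Mukaiyama) hydration, bypassing the epoxide. Setting out from 17, Mn(dpm)3 (10 mol%, a trivalent manganese tris-diketonate), PhSiH3 and O2 in iPrOH/CH2Cl2 at 0 °C generate the benzylic C3 radical. This is trapped by O2 on the face anti to the neighbouring octanoate to give the tertiary hydroperoxide benzyl (1S,2R,3S)-1-{[(benzyloxy)carbonyl]amino}-3-hydroperoxy-2-(octanoyloxy)-3-phenylcyclopentane-1-carboxylate F7. Reduction in the same pot with P(OEt)3 comes back to the route at 20.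

**Further compounds**
F1 | step 2 | (2S,5R)-5-[(1R)-1-hydroxy-2-oxo-2-phenylethyl]-3,6-dimethoxy-2-(propan-2-yl)-2,5-dihydropyrazine | COC1=N[C@@H](C(C)C)C(OC)=N[C@@H]1[C@@H](O)C(=O)c1ccccc1
F2 | step 7 | prop-2-en-1-yl (2R,3S)-2-{[(benzyloxy)carbonyl]amino}-3-hydroxy-4-phenylpent-4-enoate | C=CCOC(=O)[C@H](NC(=O)OCc1ccccc1)[C@@H](O)C(=C)c1ccccc1
F3 | step 7 | 3-benzyl 4-(prop-2-en-1-yl) (4R,5S)-2,2-dimethyl-5-(1-phenylethenyl)-1,3-oxazolidine-3,4-dicarboxylate | CC1(C)O[C@@H](C(=C)c2ccccc2)[C@H](C(=O)OCC=C)N1C(=O)OCc1ccccc1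
F4 | step 7 | benzyl (5S)-2,2-dimethyl-5-(1-phenylethenyl)-4-[(prop-2-en-1-yloxy)(trimethylsilyloxy)methylidene]-1,3-oxazolidine-3-carboxylate (silyl ketene acetal) | C=CCOC(O[Si](C)(C)C)=C1N(C(=O)OCc2ccccc2)C(C)(C)O[C@H]1C(=C)c1ccccc1
F5 | step 7 | 3-benzyl 4-(trimethylsilyl) (4S,5S)-2,2-dimethyl-5-(1-phenylethenyl)-4-(prop-2-en-1-yl)-1,3-oxazolidine-3,4-dicarboxylate | CC1(C)O[C@@H](C(=C)c2ccccc2)[C@@](CC=C)(C(=O)O[Si](C)(C)C)N1C(=O)OCc1ccccc1
F6 | step 7 | (4S,5S)-3-[(benzyloxy)carbonyl]-2,2-dimethyl-5-(1-phenylethenyl)-4-(prop-2-en-1-yl)-1,3-oxazolidine-4-carboxylic acid | CC1(C)O[C@@H](C(=C)c2ccccc2)[C@@](CC=C)(C(=O)O)N1C(=O)OCc1ccccc1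
F7 | step 12 | benzyl (1S,2R,3S)-1-{[(benzyloxy)carbonyl]amino}-3-hydroperoxy-2-(octanoyloxy)-3-phenylcyclopentane-1-carboxylate | O=C(OCc1ccccc1)[C@]1(NC(=O)OCc2ccccc2)CC[C@](OO)(c2ccccc2)[C@@H]1OC(=O)CCCCCCC
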